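(The numbers in the tables were generated by integration with constants of no real substance, and the scatter is random.)

The earlier runs beta, zeta and alpha followed substrate and target at different charges of coupling partner, and the new flasks larch to maple are stopped at 8.0 min.

| setting | beta | zeta | alpha | larch | cedar | ash | oak | maple |
|---|---|---|---|---|---|---|---|---|
| substrate | 0.010 M | 0.010 M | 0.010 M | 0.010 M | 0.010 M | 0.010 M | 0.010 M | 0.010 M |
| coupling partner | 0.43 equiv | 0.85 equiv | 1.7 equiv | 0.400 equiv | 0.600 equiv | 0.800 equiv | 1.20 equiv | 2.00 equiv |
| remark | run made earlier | run made earlier | run made earlier |  |  |  |  |  |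
| time |  |  |  | 8.0 min | 8.0 min | 8.0 min | 8.0 min | 8.0 min |

| run | time / min | target / % | substrate / % |
|---|---|---|---|
| beta | 0.333 | 0 | 81.4 |
| beta | 0.667 | 0.7 | 67.8 |
| beta | 1.00 | 0.3 | 58.2 |
| beta | 2.00 | 0 | 36.8 |
| beta | 4.00 | 0.1 | 19.2 |
| zeta | 0.333 | 0 | 78.0 |
| zeta | 0.667 | 0 | 63.3 |
| zeta | 1.00 | 0 | 52.0 |
| zeta | 2.00 | 0.4 | 31.2 |
| zeta | 4.00 | 1.8 | 15.9 |
| alpha | 0.333 | 0.2 | 71.1 |
| alpha | 0.667 | 0.4 | 53.6 |
| alpha | 1.00 | 0 | 42.1 |
| alpha | 2.00 | 0.5 | 22.4 |
| alpha | 4.00 | 3.4 | 10.0 |

(each reading ± 0.5 percentage points)

- "hardly changes" means that all values lie within two and a half points (for a concentration: within two and a half percent of the largest)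

* amount of target at the end, in percent of the substrate charged for larch, cedar, ash, oak, maple, in this order
* the course of these numbers from the first flask to the last (rises all the way / falls, then rises / falls all the way / hardly changes / rises, then falls)

At the first reading the beta run has 81.4 % of its substrate left and the alpha run 71.1 %. The logarithm of the fraction left, divided by the time, gives a pseudo-first-order loss rate of 0.618 min⁻¹ at 0.43 equiv and 1.02 min⁻¹ at 1.7 equiv. A straight line through these two points does not reach zero at zero charge, so substrate has a loss of its own beside capture by coupling partner. The crossover charge, the charge at which capture equals that own loss on this line, is 1.50. Own loss over capture is then the crossover divided by the charge. By this reckoning, capture takes 21.0 % of the lost substrate in larch and a larger 57.1 % in maple, so target is expected to climb along the row.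

The forecast gives 0.5 %, 1.2 %, 2.5 %, 5 % and 10 %, a course that rises all the way, on the ground that “No data show target being consumed, so it should rise throughout.”

The flasks give 1.40 %, 2.56 %, 3.78 %, 6.17 % and 10.2 %, a course that rises all the way, within the margin of the forecast.

    substrate + coupling partner → intermediate A (k = 0.810 M⁻¹ s⁻¹)
    coupling partner + intermediate A → intermediate B (k = 2.50 M⁻¹ s⁻¹)
    substrate ⇌ intermediate C (K = 5.70, k = 0.00780 s⁻¹)
    intermediate B → intermediate D (k = 0.00460 s⁻¹)
    intermediate D ⇌ target (K = 0.370, k = 0.0520 s⁻¹)
    coupling partner ⇌ dormant form (K = 0.970, k = 0.0400 s⁻¹)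
    substrate → decomposition product (k = 1.70 × 10⁻⁵ s⁻¹)
    coupling partner → decomposed reagent (k = 0.00160 s⁻¹)

At 8.00 min, maple, charged above the crossover of 1.50, holds 52.0 % of its substrate as intermediate A, intermediate B, intermediate D and target together, more than the 42.1 % in intermediate C. Larch, charged below the crossover, holds 15.1 % in those forms against 71.9 % in intermediate C. Target in maple stands at 10.2 %, and the run without its falling back to intermediate D gives 37.0 %. The rising course would turn to another shape in the run without the falling back of dormant form to coupling partner, where the step from larch to maple shrinks from 8.8 percentage points to 2.2 points.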